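**Remarks on the chemistry (assumptions)**

- Carbon atoms are referred to throughout by the locants of 19 named as a bicyclo[3.2.1]oct-3-en-2-yl acetate: C1 = MeO-bearing bridgehead, C2 = CH–OAc, C3(OMe)=C4 = enol ether, C5 = allyl-bearing bridgehead, C6 = CH–CH3, C7 = CH–aryl, C8 = bridging C=O. "Endo" on C6/C7 means toward the C2–C4 bridge, "exo" toward C8.
- In step 9 the antipode of the chiral iodoarene catalyst is chosen that gives the 5S spiro centre of 12; which antipode this is has to be established on the first run.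

## Structural features

1. 19 is a bicyclo[3.2.1]oct-3-ene: a cyclohexene ring (C1–C2–C3–C4–C5–C8) and a cyclopentanone ring (C1–C8–C5–C6–C7) share the unit C1–C8–C5, with the C8 ketone as the one-carbon bridge.
2. Both bridgeheads are quaternary: C5 carries the allyl group and C1 a methoxy group, and C1 lies between the C8 ketone and the oxygenated C2.
3. Five stereocentres are contiguous (C5–C6–C7–C1–C2): the C7 aryl group is endo, the C6 methyl group exo and trans to it, and the C2 acetoxy group is on the lower face, syn to the aryl group and anti to C8.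
4. Fragile groups: the C3(OMe)=C4 enol ether next to the allylic acetate (acid), the acetate and the non-enolisable β-dicarbonyl array around C1 (alkoxide, retro-Claisen), the free electron-rich phenol (oxidants), and the terminal allyl group (excludes hydrogenolysis and most radical steps).
5. The real difficulty is the pair of fully substituted bridgeheads flanking C8 together with the C6/C7 stereodiad, and the absolute configuration, for which the obvious achiral building blocks (an allylphenol and a propenylphenol) offer no handle.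
6. The key step exploits C1: it bears oxygen, sits between two oxygenated carbons (C8 and C2) and carries the benzylic carbon C7. This is the array left by an acyloin-type shift of C7 from C2 to C1; undoing that shift turns the cyclopentanone ring into the six-membered ring of a bicyclo[2.2.2]oct-5-ene-2,3-dione, the Diels–Alder adduct of a masked o-benzoquinone whose ketal carbon (the future C8) can be made stereogenic by catalysis.

## Logic of the disconnections

In one sentence: the cyclopentanone ring and the MeO-bearing bridgehead of 19 are made by a ring-contracting acyloin-type 1,2-shift of C7 from C2 to C1 in the enantiopure bicyclo[2.2.2]oct-5-ene-2,3-dione 14.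

19 ⇒ 18 ⇒ 17. The aryl O–Si bond and the C2 O–acyl bond are cut. The phenol must stay masked while C1–OH is methylated, and the acetate is put on last because it does not survive base. The gain is small. The demand is a fluoride deprotection that leaves the acetate alone.

17 ⇒ 16. The C2–H bond is cut, giving the C2 ketone. This puts C2 at the oxidation level that the key step delivers and removes one stereocentre. The forward reduction must distinguish C2 from C8 and deliver hydride from the C8 side.

16 ⇒ 15. The O–CH3 bond at C1 is cut, because the oxygen on C1 arrives as a carbonyl oxygen in the key step. The demand is methylation of a tertiary hydroxyl between two ketones without alkoxide base.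

15 ⇒ 14 (key). The C1–C7 bond is cut and C7 is reconnected to C2, with C2 reverting to a MeO-bearing bridgehead and C1 to a ketone. The reason is the 1,2-dioxygenated C1/C2 pair with C7 on C1. The gain is large: the strained [3.2.1] frame with its quaternary C1 becomes a symmetric-looking [2.2.2] frame that a single cycloaddition can make. The forward step must migrate C7 (not C3) with retention and remove the methyl group from the C2 oxygen.

14 ⇒ 13. The C8 carbonyl is traced back to a spiro acyl ketal (two C8–O bonds). The ketal is the carrier of the absolute configuration and is removed under mild methanolysis before the non-enolisable 1,3-dione exists. The demand is chemoselective opening of the lactone.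

13 ⇒ 12 + 11. The C5–C6 and C2–C7 bonds are cut (retro-[4+2]). This removes both rings' bridging bonds and three stereocentres at once and leaves a flat dienone and an (E)-alkene. The forward reaction must be regioselective (C6 to C5, C7 to C2), endo for the aryl group, and selective for one face of the ketal.

12 ⇒ 8. The C8–O(acyl) bond of the spiro ketal is cut, giving a phenol with a carboxylic acid side arm on the neighbouring oxygen. The gain is an aromatic precursor. The forward dearomatisation must be enantioselective, since it sets the only stereocentre from which all others follow.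

8 ⇒ 7 ⇒ 6. The O–C(CH3)2 bond is cut and the two acid-labile protecting groups are restored. This separates the auxiliary arm from the arene. The demand is alkylation of a doubly ortho-substituted phenol.

6 ⇒ 5 ⇒ 4. The aryl–allyl bond at C5 is cut (retro-Claisen) and then the O–allyl bond. The allyl group is delivered from the oxygen that later becomes the ketal oxygen, to the only free ortho carbon, so no regiochemical question arises.

4 ⇒ 2 ⇒ 1. The aryl C–O bond at the future C8 is traced to a formyl group (retro-Dakin) and the MOM group is removed. This reaches a commercial benzaldehyde in which the two neighbouring oxygens are already differentiated.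

11 ⇒ 10 ⇒ 9. The O–Si bond is cut and the propenyl double bond is moved back to the allyl position, reaching a commercial allylphenol. The forward isomerisation must give the E isomer.

## Other disconnections considered

Alternative 1: (the first that comes to mind) cut C5–C6 and C1–C7 directly. Forward, the phenol A1 would be oxidised to the quinone monoketal A2, whose cation would undergo the biomimetic acid-promoted [5+2] cycloaddition with 11 to give A3, the racemate of 16, in very few steps. The ground for not choosing it is stereochemical: the 2-oxidopentadienyl cation from A2 is planar and achiral and the alkene has no ligating group, so nothing in either partner can control the absolute configuration. A chiral Lewis acid would find two equivalent MeO–C=C–C=O binding sites in the oxidised ring, which direct the alkene to different ring carbons. Kinetic closure of the benzylic cation on oxygen (hydrobenzofuranone) is a further competing channel. The chosen plan fixes the absolute configuration at one spiro carbon before any C–C bond is made.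

Alternative 2: cut C5–allyl and C1–C7 and form C7–O instead. An enantiopure aromatic trans-dihydrobenzofuran allyl ether A4 would be dearomatised by a para-Claisen sequence to the 3a-allyl dienone A5, and acid would then move C7 from oxygen to C1 (1,3-shift through the benzylic cation). The ground against it is the facial course of allyl transfer: the only stereo-differentiating element next to C5 is the C6 methyl group, so the allyl group should enter anti to it, whereas A5 needs allyl and methyl cis on the five-membered ring. The dienone/aryl ether Claisen equilibrium also does not favour the dearomatised side.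

Alternative 3: cut C1–C2 (retro-Claisen condensation). The cyclopentanone A6, carrying an α-keto ester arm on C5, would be closed to the trione A7, whose enol would be O-methylated to 16. The ground against it is step economy and mechanism: A6 has four stereocentres on a pentasubstituted ring that must be built linearly before the ring-forming step, which itself sets only C1. The closure also makes a strained, non-enolisable 1,3-dione at C1 under exactly the alkoxide conditions that reopen it.

Key step: step 12

## Steps

Step 1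
Reactants: 1 2-hydroxy-3,4-dimethoxybenzaldehyde
Product: 2 3,4-dimethoxy-2-(methoxymethoxy)benzaldehyde
Conditions: MOMCl, i-Pr2NEt, CH2Cl2, 0 °C → rt
Reagents that add atoms: chloromethyl methyl ether, COCCl
Why: O-alkylation of the phenol as its MOM acetal; this masks the oxygen that later becomes the phenol to be dearomatised, and the group survives peracid, carbonate base and 190 °C.

Step 2
Reactants: 2 3,4-dimethoxy-2-(methoxymethoxy)benzaldehyde
Product: 4 3,4-dimethoxy-2-(methoxymethoxy)phenol, via aryl formate 3 (not isolated)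
Conditions: mCPBA, CH2Cl2, rt; then K2CO3 (cat.), MeOH, 0 °C
Reagents that add atoms: 3-chloroperoxybenzoic acid, OOC(=O)c1cccc(Cl)c1
Why: Dakin-type Baeyer–Villiger oxidation; the electron-rich aryl group migrates in preference to hydrogen, and methanolysis of the formate gives the phenol at the future C8.

Step 3
Reactants: 4 3,4-dimethoxy-2-(methoxymethoxy)phenol
Product: 5 1-(allyloxy)-3,4-dimethoxy-2-(methoxymethoxy)benzene
Conditions: allyl bromide, K2CO3, acetone, reflux
Reagents that add atoms: allyl bromide, C=CCBr
Why: Williamson ether synthesis on the only free phenol.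

Step 4
Reactants: 5 1-(allyloxy)-3,4-dimethoxy-2-(methoxymethoxy)benzene
Product: 6 6-allyl-3,4-dimethoxy-2-(methoxymethoxy)phenol
Conditions: N,N-diethylaniline, 190 °C
Reagents that add atoms: none
Why: Aromatic Claisen rearrangement; the only unsubstituted ortho carbon is the future C5, so the allyl group can go nowhere else.

Step 5
Reactants: 6 6-allyl-3,4-dimethoxy-2-(methoxymethoxy)phenol
Product: 7 tert-butyl 2-[6-allyl-3,4-dimethoxy-2-(methoxymethoxy)phenoxy]-2-methylpropanoate
Conditions: BrC(CH3)2CO2t-Bu, Cs2CO3, DMF, 60 °C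
Reagents that add atoms: tert-butyl 2-bromo-2-methylpropanoate, CC(C)(Br)C(=O)OC(C)(C)C
Why: Phenoxide alkylation with a tertiary α-bromo ester (the ether synthesis used for aryloxyisobutyrates); the gem-dimethyl group later assists spirolactonisation and shields one ketal face.

Step 6
Reactants: 7 tert-butyl 2-[6-allyl-3,4-dimethoxy-2-(methoxymethoxy)phenoxy]-2-methylpropanoate
Product: 8 2-(6-allyl-2-hydroxy-3,4-dimethoxyphenoxy)-2-methylpropanoic acid
Conditions: TFA/CH2Cl2/H2O, 0 °C → rt
Reagents that add atoms: none
Why: Acidolysis removes the tert-butyl ester and the MOM acetal together; water traps the methoxymethyl cation so that the electron-rich ring is not alkylated.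

Step 7
Reactants: 9 4-allyl-2,6-dimethoxyphenol
Product: 10 (E)-2,6-dimethoxy-4-(prop-1-en-1-yl)phenol
Conditions: RuHCl(CO)(PPh3)3 (1 mol%), toluene, 80 °C
Reagents that add atoms: none
Why: Metal-hydride-catalysed alkene isomerisation into conjugation with the arene; the E isomer is the thermodynamic product.

Step 8
Reactants: 10 (E)-2,6-dimethoxy-4-(prop-1-en-1-yl)phenol
Product: 11 (E)-[2,6-dimethoxy-4-(prop-1-en-1-yl)phenoxy]triisopropylsilane
Conditions: TIPSOTf, 2,6-lutidine, CH2Cl2, 0 °C → rt
Reagents that add atoms: triisopropylsilyl trifluoromethanesulfonate, CC(C)[Si](OS(=O)(=O)C(F)(F)F)(C(C)C)C(C)C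
Why: Silylation of the hindered phenol; the TIPS ether keeps the arene electron-rich, should survive carbonate/methanol, Mg(II) and MeOTf, and is removed by fluoride at the end.

Step 9
Reactants: 8 2-(6-allyl-2-hydroxy-3,4-dimethoxyphenoxy)-2-methylpropanoic acid
Product: 12 (5S)-10-allyl-7,8-dimethoxy-3,3-dimethyl-1,4-dioxaspiro[4.5]deca-7,9-diene-2,6-dione
Conditions: C2-symmetric chiral iodoarene (2-iodoresorcinol bis(N-mesityl-lactamide) ether, 10 mol%), mCPBA (1.3 equiv), CH2Cl2/(CF3)2CHOH, −20 °C
Reagents that add atoms: none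
Why: Enantioselective oxidative dearomatising spirolactonisation by an aryl-λ3-iodane made in situ; the phenol is bound to iodine(III) and the tethered carboxylate attacks the ipso carbon (future C8) in a 5-exo mode, so the tether fixes the regiochemistry. The spiro centre, the only stereocentre at this stage, is set by the catalyst.

Step 10
Reactants: 12 (5S)-10-allyl-7,8-dimethoxy-3,3-dimethyl-1,4-dioxaspiro[4.5]deca-7,9-diene-2,6-dione; 11 (E)-[2,6-dimethoxy-4-(prop-1-en-1-yl)phenoxy]triisopropylsilane
Product: 13 (1S,2S,4S,7S,8R)-1-allyl-8-[3,5-dimethoxy-4-(triisopropylsilyloxy)phenyl]-4,5-dimethoxy-5',5',7-trimethylspiro[bicyclo[2.2.2]oct-5-ene-2,2'-[1,3]dioxolane]-3,4'-dione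
Conditions: 11 (3 equiv), toluene, 110 °C, sealed tube, dark
Reagents that add atoms: none
Why: Inverse-electron-demand Diels–Alder reaction of a masked o-benzoquinone with an electron-rich styrene; the nucleophilic CH(CH3) carbon bonds to the δ-carbon C5 and the benzylic carbon to the MeO-bearing α-carbon C2, the polarity-matched orientation. Aryl endo and methyl exo follow from the E-alkene, and the dienophile should add on the ketal face of the lactone acyl oxygen, away from the O–C(CH3)2 face whose methyl groups overhang C5; this sets C5, C6 and C7 in the absolute sense dictated by the spiro centre.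

Step 11
Reactants: 13 (1S,2S,4S,7S,8R)-1-allyl-8-[3,5-dimethoxy-4-(triisopropylsilyloxy)phenyl]-4,5-dimethoxy-5',5',7-trimethylspiro[bicyclo[2.2.2]oct-5-ene-2,2'-[1,3]dioxolane]-3,4'-dione
Product: 14 (1S,4S,7S,8R)-1-allyl-8-[3,5-dimethoxy-4-(triisopropylsilyloxy)phenyl]-4,5-dimethoxy-7-methylbicyclo[2.2.2]oct-5-ene-2,3-dione
Conditions: K2CO3 (0.2 equiv), MeOH/THF, 0 °C
Reagents that add atoms: none
Why: Methoxide opens the acyl-ketal lactone at its carbonyl group and the hemiketal alkoxide collapses to the C8 ketone, releasing the auxiliary arm as its methyl ester; no stereocentre of the carbocycle is touched, and the free 1,2-dione is what step 12 needs for two-point binding.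

Step 12
Reactants: 14 (1S,4S,7S,8R)-1-allyl-8-[3,5-dimethoxy-4-(triisopropylsilyloxy)phenyl]-4,5-dimethoxy-7-methylbicyclo[2.2.2]oct-5-ene-2,3-dione
Product: 15 (1R,5S,6S,7R)-5-allyl-7-[3,5-dimethoxy-4-(triisopropylsilyloxy)phenyl]-1-hydroxy-3-methoxy-6-methylbicyclo[3.2.1]oct-3-ene-2,8-dione
Conditions: MgBr2·OEt2 (3 equiv), CH2Cl2, 0 °C → rt; then aq. NH4Cl
Reagents that add atoms: none
Why: Proposed new method: a dealkylative acyloin (α-ketol-type) 1,2-shift of a bridgehead α-methoxy ketone, whose closest known reaction types are the α-ketol rearrangement of bridged α-hydroxy ketones (bicyclo[2.2.2]octane to bicyclo[3.2.1]octane) and the pinacol-type rearrangement of 1-methoxybicyclo[2.2.2]oct-5-en-2-yl cations. Mg(II) chelates the syn-periplanar C8/C1 1,2-dione, which makes C1 strongly electrophilic and leaves the lone pairs of the bridgehead methoxy group on C2 free. The C2–C7 bond lies about 60° out of the C1 carbonyl plane and overlaps with its π* orbital; it migrates suprafacially to C1 as the methoxy oxygen pushes, and bromide removes the methyl group from the resulting oxocarbenium ion at C2, which makes the shift irreversible. Ring closure: the cyclopentanone C1–C8–C5–C6–C7 forms by this 1,2-carbon shift, that is by contraction of the six-membered ring C2–C1–C8–C5–C6–C7, while the ring C2–C3–C4–C5–C6–C7 gains C1 and becomes the seven-membered perimeter. Stereocentres: C7 migrates with retention, so the aryl group that was syn to C3=C4 in 14 becomes the 7-endo aryl group; the new quaternary C1 can form only on the carbonyl face that C7 already faces, so its configuration is dictated by the bicyclic frame and through it by C5; C5 and C6 are untouched and the C2 stereocentre is spent. The selectivity needed is migration of C7 and not of the equally well aligned vinylic C3: C7 is a benzylic carbon with an electron-rich aryl group and so has high migratory aptitude, whereas C3 is an sp2 carbon bearing an inductively withdrawing methoxy group whose π-participation would place charge on the unstabilised C4. Thermodynamics point the same way, since only C7 migration gives a C2 ketone conjugated with the C3(OMe)=C4 enol ether and relieves the eclipsed 1,2-dione.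

Step 13
Reactants: 15 (1R,5S,6S,7R)-5-allyl-7-[3,5-dimethoxy-4-(triisopropylsilyloxy)phenyl]-1-hydroxy-3-methoxy-6-methylbicyclo[3.2.1]oct-3-ene-2,8-dione
Product: 16 (1R,5S,6S,7R)-5-allyl-7-[3,5-dimethoxy-4-(triisopropylsilyloxy)phenyl]-1,3-dimethoxy-6-methylbicyclo[3.2.1]oct-3-ene-2,8-dione
Conditions: MeOTf, 2,6-di-tert-butyl-4-methylpyridine, CH2Cl2, rt
Reagents that add atoms: methyl trifluoromethanesulfonate, COS(=O)(=O)C(F)(F)F
Why: SN2 methylation of the tertiary hydroxyl with a strong electrophile and a hindered, non-nucleophilic base; alkoxide bases are avoided because the non-enolisable 1,3-dione would undergo retro-Claisen opening.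

Step 14
Reactants: 16 (1R,5S,6S,7R)-5-allyl-7-[3,5-dimethoxy-4-(triisopropylsilyloxy)phenyl]-1,3-dimethoxy-6-methylbicyclo[3.2.1]oct-3-ene-2,8-dione
Product: 17 (1S,2R,5S,6S,7R)-5-allyl-7-[3,5-dimethoxy-4-(triisopropylsilyloxy)phenyl]-2-hydroxy-1,3-dimethoxy-6-methylbicyclo[3.2.1]oct-3-en-8-one
Conditions: NaBH4, CeCl3·7H2O, MeOH, −78 °C
Reagents that add atoms: none
Why: Luche reduction; 1,2-addition of hydride to the conjugated C2 ketone, which is less hindered than the C8 ketone between two quaternary bridgeheads. Hydride should enter from the face syn to C8, because the opposite face is covered by the endo aryl group on C7, giving the C2 hydroxyl on the aryl side (the C1 descriptor changes from R to S for CIP reasons only).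

Step 15
Reactants: 17 (1S,2R,5S,6S,7R)-5-allyl-7-[3,5-dimethoxy-4-(triisopropylsilyloxy)phenyl]-2-hydroxy-1,3-dimethoxy-6-methylbicyclo[3.2.1]oct-3-en-8-one
Product: 18 (1S,2R,5S,6S,7R)-5-allyl-7-[3,5-dimethoxy-4-(triisopropylsilyloxy)phenyl]-1,3-dimethoxy-6-methyl-8-oxobicyclo[3.2.1]oct-3-en-2-yl acetate
Conditions: Ac2O, DMAP, pyridine, CH2Cl2, rt
Reagents that add atoms: acetic anhydride, CC(=O)OC(C)=O
Why: DMAP-catalysed acylation of the only free hydroxyl; no stereocentre is affected.

Step 16
Reactants: 18 (1S,2R,5S,6S,7R)-5-allyl-7-[3,5-dimethoxy-4-(triisopropylsilyloxy)phenyl]-1,3-dimethoxy-6-methyl-8-oxobicyclo[3.2.1]oct-3-en-2-yl acetate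
Product: 19 (1S,2R,5S,6S,7R)-5-allyl-7-(4-hydroxy-3,5-dimethoxyphenyl)-1,3-dimethoxy-6-methyl-8-oxobicyclo[3.2.1]oct-3-en-2-yl acetate
Conditions: TBAF, AcOH (1:1), THF, 0 °C
Reagents that add atoms: none
Why: Fluoride cleavage of the aryl silyl ether; the acetic acid buffer keeps the medium from becoming basic, so the acetate and the β-acetoxy ketone should stay intact.

## Compound list

1 | 2-hydroxy-3,4-dimethoxybenzaldehyde | O=Cc1ccc(OC)c(OC)c1O | starting material
2 | 3,4-dimethoxy-2-(methoxymethoxy)benzaldehyde | O=Cc1ccc(OC)c(OC)c1OCOC | intermediate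
3 | 3,4-dimethoxy-2-(methoxymethoxy)phenyl formate | O=COc1ccc(OC)c(OC)c1OCOC | intermediate (not isolated)
4 | 3,4-dimethoxy-2-(methoxymethoxy)phenol | Oc1ccc(OC)c(OC)c1OCOC | intermediate
5 | 1-(allyloxy)-3,4-dimethoxy-2-(methoxymethoxy)benzene | C=CCOc1ccc(OC)c(OC)c1OCOC | intermediate
6 | 6-allyl-3,4-dimethoxy-2-(methoxymethoxy)phenol | C=CCc1cc(OC)c(OC)c(OCOC)c1O | intermediate
7 | tert-butyl 2-[6-allyl-3,4-dimethoxy-2-(methoxymethoxy)phenoxy]-2-methylpropanoate | C=CCc1cc(OC)c(OC)c(OCOC)c1OC(C)(C)C(=O)OC(C)(C)C | intermediate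
8 | 2-(6-allyl-2-hydroxy-3,4-dimethoxyphenoxy)-2-methylpropanoic acid | C=CCc1cc(OC)c(OC)c(O)c1OC(C)(C)C(=O)O | intermediate
9 | 4-allyl-2,6-dimethoxyphenol | C=CCc1cc(OC)c(O)c(OC)c1 | starting material
10 | (E)-2,6-dimethoxy-4-(prop-1-en-1-yl)phenol | C/C=C/c1cc(OC)c(O)c(OC)c1 | intermediate
11 | (E)-[2,6-dimethoxy-4-(prop-1-en-1-yl)phenoxy]triisopropylsilane | C/C=C/c1cc(OC)c(O[Si](C(C)C)(C(C)C)C(C)C)c(OC)c1 | intermediate
12 | (5S)-10-allyl-7,8-dimethoxy-3,3-dimethyl-1,4-dioxaspiro[4.5]deca-7,9-diene-2,6-dione | C=CCC1=CC(OC)=C(OC)C(=O)[C@]12OC(C)(C)C(=O)O2 | intermediate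
13 | (1S,2S,4S,7S,8R)-1-allyl-8-[3,5-dimethoxy-4-(triisopropylsilyloxy)phenyl]-4,5-dimethoxy-5',5',7-trimethylspiro[bicyclo[2.2.2]oct-5-ene-2,2'-[1,3]dioxolane]-3,4'-dione (aryl syn to C5=C6, 7-methyl syn to the spiro/keto bridge) | C=CC[C@]12C=C(OC)[C@](OC)(C(=O)[C@]13OC(C)(C)C(=O)O3)[C@@H](c4cc(OC)c(O[Si](C(C)C)(C(C)C)C(C)C)c(OC)c4)[C@@H]2C | intermediate
14 | (1S,4S,7S,8R)-1-allyl-8-[3,5-dimethoxy-4-(triisopropylsilyloxy)phenyl]-4,5-dimethoxy-7-methylbicyclo[2.2.2]oct-5-ene-2,3-dione | C=CC[C@]12C=C(OC)[C@](OC)(C(=O)C1=O)[C@@H](c3cc(OC)c(O[Si](C(C)C)(C(C)C)C(C)C)c(OC)c3)[C@@H]2C | intermediate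
15 | (1R,5S,6S,7R)-5-allyl-7-[3,5-dimethoxy-4-(triisopropylsilyloxy)phenyl]-1-hydroxy-3-methoxy-6-methylbicyclo[3.2.1]oct-3-ene-2,8-dione | C=CC[C@]12C=C(OC)C(=O)[C@](O)(C1=O)[C@@H](c1cc(OC)c(O[Si](C(C)C)(C(C)C)C(C)C)c(OC)c1)[C@@H]2C | intermediate
16 | (1R,5S,6S,7R)-5-allyl-7-[3,5-dimethoxy-4-(triisopropylsilyloxy)phenyl]-1,3-dimethoxy-6-methylbicyclo[3.2.1]oct-3-ene-2,8-dione | C=CC[C@]12C=C(OC)C(=O)[C@](OC)(C1=O)[C@@H](c1cc(OC)c(O[Si](C(C)C)(C(C)C)C(C)C)c(OC)c1)[C@@H]2C | intermediate
17 | (1S,2R,5S,6S,7R)-5-allyl-7-[3,5-dimethoxy-4-(triisopropylsilyloxy)phenyl]-2-hydroxy-1,3-dimethoxy-6-methylbicyclo[3.2.1]oct-3-en-8-one | C=CC[C@]12C=C(OC)[C@@H](O)[C@](OC)(C1=O)[C@@H](c1cc(OC)c(O[Si](C(C)C)(C(C)C)C(C)C)c(OC)c1)[C@@H]2C | intermediate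
18 | (1S,2R,5S,6S,7R)-5-allyl-7-[3,5-dimethoxy-4-(triisopropylsilyloxy)phenyl]-1,3-dimethoxy-6-methyl-8-oxobicyclo[3.2.1]oct-3-en-2-yl acetate | C=CC[C@]12C=C(OC)[C@@H](OC(C)=O)[C@](OC)(C1=O)[C@@H](c1cc(OC)c(O[Si](C(C)C)(C(C)C)C(C)C)c(OC)c1)[C@@H]2C | intermediate
19 | (1S,2R,5S,6S,7R)-5-allyl-7-(4-hydroxy-3,5-dimethoxyphenyl)-1,3-dimethoxy-6-methyl-8-oxobicyclo[3.2.1]oct-3-en-2-yl acetate (CNP0373655.1) | C=CC[C@]12C=C(OC)[C@@H](OC(C)=O)[C@](OC)(C1=O)[C@@H](c1cc(OC)c(O)c(OC)c1)[C@@H]2C | target

## Step count and least certain steps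

Total step count: 16. Longest linear sequence: 14 steps (1 → 19 through steps 1–6 and 9–16); the dienophile branch (steps 7 and 8) joins at step 10.

**Step 12 (key step, proposed new method).** The most likely failure is that the wrong bond moves or that none moves. The vinylic C3 is as well aligned as C7 and could migrate instead. The C2–C7 bond could also break heterolytically to a benzylic cation and a chelated dienolate, followed by closure on oxygen or loss of configuration at C7. A Lewis acid as mild as Mg(II) may not trigger the shift at all. The fallback uses known chemistry, sets out from 6 and comes back at 15. Compound 6 is oxidised with PhI(OAc)2 in aqueous acetonitrile to the quinone 2-allyl-5-methoxy-6-(methoxymethoxy)cyclohexa-2,5-diene-1,4-dione F1. A chiral Ti(IV)–TADDOLate (from TiCl4/Ti(OiPr)4) then promotes the [5+2] cycloaddition of F1 with 11, a known asymmetric reaction class of 2-alkoxy-1,4-benzoquinones with propenylbenzenes, to the diosphenol (1R,5S,6S,7R)-5-allyl-7-[3,5-dimethoxy-4-(triisopropylsilyloxy)phenyl]-3-hydroxy-1-(methoxymethoxy)-6-methylbicyclo[3.2.1]oct-3-ene-2,8-dione F2. O-Methylation of the enol with TMSCHN2 gives (1R,5S,6S,7R)-5-allyl-7-[3,5-dimethoxy-4-(triisopropylsilyloxy)phenyl]-3-methoxy-1-(methoxymethoxy)-6-methylbicyclo[3.2.1]oct-3-ene-2,8-dione F3, and removal of the MOM group (Me2BBr, CH2Cl2, −78 °C) gives 15.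

**Step 10.** The most likely failure is exo approach of the aryl group, because in the endo mode the exo C-methyl group has to pass the spiro ketal; this would lead to the C6/C7-epimeric series. Leakage to the other ketal face and a slow reaction of the tetrasubstituted, donor-substituted diene (so that thermal decomposition of 12 competes) are the other risks. The fallback leaves the [4+2] manifold, sets out from 6 and comes back at 15. PhI(OAc)2 in methanol converts 6 into the quinone monoketal 2-allyl-4,4,5-trimethoxy-6-(methoxymethoxy)cyclohexa-2,5-dien-1-one F4. Its TMSOTf-promoted cationic [5+2] cycloaddition with 11, in which the methyl group faces only the flat C8 carbonyl and the MOM acetal is cleaved in the same medium, would give 15 as the racemate. This would have to be resolved by chromatography on a chiral stationary phase before it re-enters at step 13.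

**Step 9.** The most likely failure is insufficient enantioselectivity with this doubly ortho-substituted, tetra-oxygenated phenol, or competing oxidation of the product diene by the peracid. The fallback replaces catalyst control by a chiral-pool auxiliary whose spiro epimers are separable diastereomers; it sets out from 6 and comes back at 14. Mitsunobu reaction of 6 with ethyl (S)-lactate (inversion) gives ethyl (2R)-2-[6-allyl-3,4-dimethoxy-2-(methoxymethoxy)phenoxy]propanoate F5. Saponification and mild aqueous acid give (2R)-2-(6-allyl-2-hydroxy-3,4-dimethoxyphenoxy)propanoic acid F6. Oxidation with PhI(OAc)2 gives (3R,5S)-10-allyl-7,8-dimethoxy-3-methyl-1,4-dioxaspiro[4.5]deca-7,9-diene-2,6-dione F7 together with its spiro epimer (3R,5R)-10-allyl-7,8-dimethoxy-3-methyl-1,4-dioxaspiro[4.5]deca-7,9-diene-2,6-dione F8, which is removed by chromatography. Cycloaddition of F7 with 11 as in step 10 gives (1S,2S,4S,5'R,7S,8R)-1-allyl-8-[3,5-dimethoxy-4-(triisopropylsilyloxy)phenyl]-4,5-dimethoxy-5',7-dimethylspiro[bicyclo[2.2.2]oct-5-ene-2,2'-[1,3]dioxolane]-3,4'-dione F9, and methanolysis as in step 11 gives 14.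

**Step 13.** The most likely failure is that the tertiary hydroxyl, deactivated by two flanking ketones and crowded, reacts too slowly, so that forcing conditions start retro-Claisen or acyloin equilibration. The fallback changes the order so that the hydroxyl is methylated when only one ketone flanks it; it sets out from 15 and comes back at 18. Luche reduction of 15 gives the diol (1S,2S,5S,6S,7R)-5-allyl-7-[3,5-dimethoxy-4-(triisopropylsilyloxy)phenyl]-1,2-dihydroxy-3-methoxy-6-methylbicyclo[3.2.1]oct-3-en-8-one F10. Acetylation of the secondary hydroxyl alone (Ac2O, pyridine) gives (1S,2S,5S,6S,7R)-5-allyl-7-[3,5-dimethoxy-4-(triisopropylsilyloxy)phenyl]-1-hydroxy-3-methoxy-6-methyl-8-oxobicyclo[3.2.1]oct-3-en-2-yl acetate F11. Methylation with MeOTf and 2,6-di-tert-butyl-4-methylpyridine then gives 18.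

## Further compounds

F1 | step 12 | 2-allyl-5-methoxy-6-(methoxymethoxy)cyclohexa-2,5-diene-1,4-dione | C=CCC1=CC(=O)C(OC)=C(OCOC)C1=O
F2 | step 12 | (1R,5S,6S,7R)-5-allyl-7-[3,5-dimethoxy-4-(triisopropylsilyloxy)phenyl]-3-hydroxy-1-(methoxymethoxy)-6-methylbicyclo[3.2.1]oct-3-ene-2,8-dione | C=CC[C@]12C=C(O)C(=O)[C@](OCOC)(C1=O)[C@@H](c1cc(OC)c(O[Si](C(C)C)(C(C)C)C(C)C)c(OC)c1)[C@@H]2C
F3 | step 12 | (1R,5S,6S,7R)-5-allyl-7-[3,5-dimethoxy-4-(triisopropylsilyloxy)phenyl]-3-methoxy-1-(methoxymethoxy)-6-methylbicyclo[3.2.1]oct-3-ene-2,8-dione | C=CC[C@]12C=C(OC)C(=O)[C@](OCOC)(C1=O)[C@@H](c1cc(OC)c(O[Si](C(C)C)(C(C)C)C(C)C)c(OC)c1)[C@@H]2C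
F4 | step 10 | 2-allyl-4,4,5-trimethoxy-6-(methoxymethoxy)cyclohexa-2,5-dien-1-one | C=CCC1=CC(OC)(OC)C(OC)=C(OCOC)C1=O
F5 | step 9 | ethyl (2R)-2-[6-allyl-3,4-dimethoxy-2-(methoxymethoxy)phenoxy]propanoate | C=CCc1cc(OC)c(OC)c(OCOC)c1O[C@H](C)C(=O)OCC
F6 | step 9 | (2R)-2-(6-allyl-2-hydroxy-3,4-dimethoxyphenoxy)propanoic acid | C=CCc1cc(OC)c(OC)c(O)c1O[C@H](C)C(=O)O
F7 | step 9 | (3R,5S)-10-allyl-7,8-dimethoxy-3-methyl-1,4-dioxaspiro[4.5]deca-7,9-diene-2,6-dione | C=CCC1=CC(OC)=C(OC)C(=O)[C@]12O[C@H](C)C(=O)O2
F8 | step 9 | (3R,5R)-10-allyl-7,8-dimethoxy-3-methyl-1,4-dioxaspiro[4.5]deca-7,9-diene-2,6-dione | C=CCC1=CC(OC)=C(OC)C(=O)[C@@]12O[C@H](C)C(=O)O2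
F9 | step 9 | (1S,2S,4S,5'R,7S,8R)-1-allyl-8-[3,5-dimethoxy-4-(triisopropylsilyloxy)phenyl]-4,5-dimethoxy-5',7-dimethylspiro[bicyclo[2.2.2]oct-5-ene-2,2'-[1,3]dioxolane]-3,4'-dione | C=CC[C@]12C=C(OC)[C@](OC)(C(=O)[C@]13O[C@H](C)C(=O)O3)[C@@H](c4cc(OC)c(O[Si](C(C)C)(C(C)C)C(C)C)c(OC)c4)[C@@H]2C
F10 | step 13 | (1S,2S,5S,6S,7R)-5-allyl-7-[3,5-dimethoxy-4-(triisopropylsilyloxy)phenyl]-1,2-dihydroxy-3-methoxy-6-methylbicyclo[3.2.1]oct-3-en-8-one | C=CC[C@]12C=C(OC)[C@@H](O)[C@](O)(C1=O)[C@@H](c1cc(OC)c(O[Si](C(C)C)(C(C)C)C(C)C)c(OC)c1)[C@@H]2C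
F11 | step 13 | (1S,2S,5S,6S,7R)-5-allyl-7-[3,5-dimethoxy-4-(triisopropylsilyloxy)phenyl]-1-hydroxy-3-methoxy-6-methyl-8-oxobicyclo[3.2.1]oct-3-en-2-yl acetate | C=CC[C@]12C=C(OC)[C@@H](OC(C)=O)[C@](O)(C1=O)[C@@H](c1cc(OC)c(O[Si](C(C)C)(C(C)C)C(C)C)c(OC)c1)[C@@H]2C
A1 | alternative 1 | 6-allyl-2,3,4-trimethoxyphenol | C=CCc1cc(OC)c(OC)c(OC)c1O
A2 | alternative 1 | 2-allyl-4,4,5,6-tetramethoxycyclohexa-2,5-dien-1-one | C=CCC1=CC(OC)(OC)C(OC)=C(OC)C1=O
A3 | alternative 1 | racemate of 16, rac-(1R,5S,6S,7R)-5-allyl-7-[3,5-dimethoxy-4-(triisopropylsilyloxy)phenyl]-1,3-dimethoxy-6-methylbicyclo[3.2.1]oct-3-ene-2,8-dione (one enantiomer drawn) | C=CC[C@]12C=C(OC)C(=O)[C@](OC)(C1=O)[C@@H](c1cc(OC)c(O[Si](C(C)C)(C(C)C)C(C)C)c(OC)c1)[C@@H]2C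
A4 | alternative 2 | (2R,3R)-6-(allyloxy)-2-[3,5-dimethoxy-4-(triisopropylsilyloxy)phenyl]-5,7-dimethoxy-3-methyl-2,3-dihydro-1-benzofuran (trans) | C[C@H]1[C@H](c2cc(OC)c(O[Si](C(C)C)(C(C)C)C(C)C)c(OC)c2)Oc2c1cc(OC)c(OCC=C)c2OC
A5 | alternative 2 | 3a-allyl-2-[3,5-dimethoxy-4-(triisopropylsilyloxy)phenyl]-5,7-dimethoxy-3-methyl-3,3a-dihydro-1-benzofuran-6(2H)-one, 3a-allyl cis to 3-methyl, 2-aryl trans to 3-methyl | C=CC[C@]12C=C(OC)C(=O)C(OC)=C1O[C@@H](c1cc(OC)c(O[Si](C(C)C)(C(C)C)C(C)C)c(OC)c1)[C@@H]2C
A6 | alternative 3 | methyl 3-{1-allyl-3-[3,5-dimethoxy-4-(triisopropylsilyloxy)phenyl]-4-methoxy-2-methyl-5-oxocyclopentyl}-2-oxopropanoate, ring C1–C3 configured as C5, C6, C7 of 19, C4 epimers | C=CC[C@]1(CC(=O)C(=O)OC)C(=O)C(OC)[C@@H](c2cc(OC)c(O[Si](C(C)C)(C(C)C)C(C)C)c(OC)c2)[C@@H]1C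
A7 | alternative 3 | (1R,5R,6S,7R)-5-allyl-7-[3,5-dimethoxy-4-(triisopropylsilyloxy)phenyl]-1-methoxy-6-methylbicyclo[3.2.1]octane-2,3,8-trione | C=CC[C@]12CC(=O)C(=O)[C@](OC)(C1=O)[C@@H](c1cc(OC)c(O[Si](C(C)C)(C(C)C)C(C)C)c(OC)c1)[C@@H]2C
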